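## The problem

The target is a profisetinidin-type tetraflavanoid. A (+)-catechin unit (2R,3S) carries one 5-deoxyflavan-3-ol unit at C6 (unit B) and one at C8 (unit M), and unit M carries a third (unit T) at C6 of its ring A. Flavan numbering is used within each unit. All three upper units are ent-fisetinidol units (2S,3R, 2,3-trans) whose C4–aryl bond lies cis to O3 and trans to the C2 aryl group. Nine of the eleven stereocentres therefore form three identical C2–C3–C4 triads, and the other two come with catechin. The 3,4-cis relation at each interflavan bond is the central difficulty, because capture of a flavan-4-yl cation, with or without a participating acyl group on O3, places the incoming arene trans to O3. The triads are remote from one another, so none can control another and each needs its own absolute control. The free compound has seventeen hydroxyl groups and is sensitive to air and base, and the benzylic C2–O1 bonds of intermediates ionise in acid, so all oxygen functions must stay masked until a final neutral step. The enabling feature is that ring A of each upper unit is a resorcinol ring without O5. Ring C of unit T can therefore be opened at the C8a–O1 aryl ether bond to leave a bromide at C8a ortho to an acyclic C2–C3–C4 chain, whose C4–aryl bond can be made with inversion from a trans oxirane and so set cis to O3.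

## Retrosynthesis

**39 to 38.** The seventeen O–benzyl bonds of 39 are cut last, which leads to the per-O-benzyl tetramer 38. Benzyl is preferred to silyl or acyl groups because it survives organomagnesium reagents, hydride, fluoride and carbonate and leaves under neutral conditions. 38 contains only ethers and no halogen, so a single hydrogenolysis is all that is asked.

**38 to 37.** Ring C of unit M is opened at C8a–O1 to give chloro alcohol 37. The neighbouring cut at O1–C2 would need a free phenol ortho to the chain, and the 2,4-dioxygenated aryl oxirane on the way to it would ionise and not react by SN2. Chloride is chosen for C8a of unit M so that it stays silent in every copper and magnesium step before this one. The forward step must join a hindered secondary benzylic alkoxide to an electron-rich aryl chloride, which calls for palladium with a bulky biaryl phosphine.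

**37 to 22 and 32.** With the O3 benzyl ether and the O2 silyl ether removed in thought (36, 35), the C4(M)–C8(catechin) bond is cut. This divides the molecule into two halves of similar size: oxirane 22 (units T and M) and bromide 32 (catechin and unit B), which reacts as its magnesium derivative 34 made through aryllithium 33. This cut uses the natural nucleophilicity of C8 and turns a trans oxirane into the 3,4-cis relation by inversion, which a cut at C4–C4a or C2–C3 would not. The forward reaction must deliver a di-ortho-substituted aryl group to a benzylic oxirane carbon by SN2 without ionising the oxirane.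

**32 to 8 and 27.** The same two cuts simplify 32. C8a–O1 of unit B gives alcohol 31 (from 30 and 29), and C4(B)–C6(catechin) gives the common oxirane 8 and the 8-bromo-6-iodo catechin ether 27, used as its magnesium derivative 28. The bromine at C8 is needed twice: it blocks C8 so that iodine, and with it unit B, goes to C6, and it is later the site of metalation for the union with 22. 27 goes back to (+)-catechin 23 through ethers 24 and 25 and bromide 26. The forward steps must tell iodide from bromide in the exchange, and the bromide of unit B from the shielded C8 bromide in the ring closure.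

**22 to 18 and 4.** Oxirane 22 is the silyl ether of the anti epoxy alcohol 21, which comes from epoxy ketone 20 by reduction, and 20 from enone 19 by epoxidation. The aldol cut of the C3–C4 double bond of 19 gives aldehyde 18, which holds the complete unit T, and methyl ketone 4, the source of ring B and C2. This is preferred to a cinnamyl alcohol epoxidation followed by aryl addition and redox adjustment at C2, because ring B and the C2 oxygen arrive in the first step. In return, the epoxidation of a hindered enone must be catalyst-controlled and the reduction chelation-controlled.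

**18 to 16.** Aldehyde 18 is the unmasked dioxolane 17. Ring C of unit T in 17 is opened at the C8a–O1 aryl ether bond to bromo alcohol 16; this is the disconnection on which the plan rests. Unlike the O1–C2 cut it never touches the C2 stereocentre, and unlike the C4–C4a cut it leaves C4 fixed by SN2 chemistry. The precursor is an acyclic chain with one free hydroxyl. The forward reaction must join the C2 alkoxide to C8a with retention, faster than β-hydride elimination, and must leave the chloride on ring A of unit M alone.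

**16 to 8 and 12.** 16 comes from 14 by benzylation of O3 (15) and desilylation. Cutting C4(T)–C6(M) in 14 gives oxirane 8 and aryl iodide 12, which reacts as its magnesium derivative 13. In 12 the iodine marks C6 of ring A of unit M, the dioxolane is the latent C4 of unit M and the chlorine is the later ring-closure site. A flavan-4-yl cation coupling would place the aryl group trans to O3; here the cis relation follows from inversion at the benzylic carbon of a trans oxirane. The nucleophile must attack the carbon next to the bromoaryl ring and not the one next to the silyloxy carbon.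

**8 to 2 and 4.** Oxirane 8, which serves units T and B, is traced through 7 and 6 to enone 5, and 5 by the aldol cut to aldehyde 2 and ketone 4. The ortho bromine of 2 has two roles: it damps ionisation of the later aryl oxirane, and it is the leaving group of the ring closure. All three stereocentres of a unit stem from one catalytic epoxidation: C3 directly, C2 by chelation-controlled reduction and C4 by inversion.

**Building blocks.** 2, 4 and 12 come from the commercial phenols 1, 3 and 9 by benzylation. For 12 this is preceded by iodination ortho to the hydroxyl group (10) and followed, after benzylation (11), by acetal formation. Only regioselective substitution is asked of these steps.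

## Roads not taken

**Alternative 1:** This plan cuts the three C2–aryl bonds of units T, M and B at the very end. Me3SiOTf would ionise three C2 acetates, each O3 acetate would close to a dioxolanylium ion, and an external catechol-type arene would attack each C2 trans to O3 to give A1.
- Merits: it has the most convergent finish of all the plans. Three B rings come from one cheap arene in one operation, and the 2,3-trans relation is secured by participation. In late-stage convergence it is better than the chosen plan, which brings ring B in early on every unit.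
- Weak points: it does not address the 3,4-cis interflavan bonds. The tris-lactol acetate core with all C4 centres is presupposed and is about as hard to make as the target. Three oxocarbenium ions on one molecule sit next to nucleophilic resorcinol rings (C6 and C8 of unit T are free), which invites intramolecular and intermolecular Friedel–Crafts competition. The acetates then cost a further step.
- Comparison: the chosen plan makes each triad by SN2 and chelation control on small molecules and pays with a longer sequence.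

**Alternative 2:** This plan cuts C3–C4 and the O1–C2 bond (as a lactone) of units M and B at once. Cs2CO3 would release two o-quinone methides from a bis(sulfone) on the catechin core, and a chiral triazolium carbene would turn an acyl imidazole into an azolium enolate that adds to each, giving bis-lactone A2.
- Merits: two rings and four stereocentres form in one catalytic step, the catalyst sets the absolute sense, and 3,4-cis is the innate outcome of this annulation, which is the hard relation here. For units M and B it is clearly shorter than the chosen plan.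
- Weak points: each o-quinone methide carries the doubly ortho-substituted catechin ring on its methide carbon, and both must react. A2 still lacks ring B and C2 of both units, so two aryl additions to lactones and two substrate-controlled lactol reductions remain. The bromide of A2 would have to be joined to the sp3 C4 of unit T with stereocontrol, so the hardest interflavan bond is only postponed.
- Comparison: the chosen plan treats all three units alike and sets C2 together with C3.

**Alternative 3:** This plan cuts C4–C4a of ring C in unit T. Pd2(dba)3 with Xantphos and K3PO4 would arylate the enolate of an α-aryloxy ketone with a ring-A iodide and give flavan-3-one A3, which equilibrates to the 2,4-trans isomer.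
- Merits: it is very short, and the thermodynamic 2,4-trans relation is the one the target needs. For unit T alone it needs fewer steps than the chosen plan.
- Weak points: A3 is racemic and both C2 and C4 are enolisable, so there is no absolute control and a resolution would be needed. The later ketone reduction must place O3 cis to the C4 aryl group under reagent control. Flavan-3-ones enolise and oxidise easily, and racemic units would multiply diastereomers in a tetramer.
- Comparison: the chosen plan has absolute control from the epoxidation onward and configurationally stable intermediates.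

Key step: step 13

Remark: poly-L-leucine is taken to give the (2R,3S) epoxy ketone as with the parent chalcone, since the ring substituents do not change the priorities at the oxirane carbons.

## Route

Step 1
Reactants: 1 2-bromo-4-hydroxybenzaldehyde
Product: 2 4-(benzyloxy)-2-bromobenzaldehyde
Conditions: BnBr, K2CO3, DMF, rt
Reagents that add atoms: benzyl bromide, BrCc1ccccc1
Why: Williamson etherification of the phenoxide; the aldehyde has no enolisable position and is untouched.

Step 2
Reactants: 3 1-(3,4-dihydroxyphenyl)ethan-1-one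
Product: 4 1-[3,4-bis(benzyloxy)phenyl]ethan-1-one
Conditions: BnBr, K2CO3, DMF, 60 °C
Reagents that add atoms: benzyl bromide, BrCc1ccccc1
Why: Double Williamson etherification; O-alkylation of the phenoxides is far faster than any enolate alkylation under carbonate.

Step 3
Reactants: 2 4-(benzyloxy)-2-bromobenzaldehyde; 4 1-[3,4-bis(benzyloxy)phenyl]ethan-1-one
Product: 5 (E)-3-[4-(benzyloxy)-2-bromophenyl]-1-[3,4-bis(benzyloxy)phenyl]prop-2-en-1-one
Conditions: KOH, EtOH/THF, rt
Reagents that add atoms: none
Why: Claisen–Schmidt condensation; the non-enolisable aldehyde takes the enolate of 4 and dehydration gives the conjugated E enone.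

Step 4
Reactants: 5 (E)-3-[4-(benzyloxy)-2-bromophenyl]-1-[3,4-bis(benzyloxy)phenyl]prop-2-en-1-one
Product: 6 [(2R,3S)-3-[4-(benzyloxy)-2-bromophenyl]oxiran-2-yl][3,4-bis(benzyloxy)phenyl]methanone (trans oxirane)
Conditions: poly-L-leucine, urea–H2O2, DBU, THF, rt
Reagents that add atoms: hydrogen peroxide (as its urea adduct), OO
Why: Juliá–Colonna epoxidation: hydroperoxide adds to the enone inside the helical peptide and closes to the trans oxirane, and poly-L-leucine should give the (2R,3S) isomer as with chalcone itself. This fixes the later C3 and the centre from which C4 is derived; the enantiomeric purity can be raised by recrystallisation.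

Step 5
Reactants: 6 [(2R,3S)-3-[4-(benzyloxy)-2-bromophenyl]oxiran-2-yl][3,4-bis(benzyloxy)phenyl]methanone
Product: 7 (S)-[3,4-bis(benzyloxy)phenyl][(2S,3S)-3-[4-(benzyloxy)-2-bromophenyl]oxiran-2-yl]methanol (anti epoxy alcohol)
Conditions: Zn(BH4)2, Et2O, −20 °C; aq. NH4Cl
Reagents that add atoms: none
Why: Chelation-controlled reduction (Cram chelate model): zinc bridges the carbonyl and oxirane oxygens and hydride enters from the side of the oxirane C–H. This should give the anti epoxy alcohol, which corresponds to the 2,3-trans relation of the flavan.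

Step 6
Reactants: 7 (S)-[3,4-bis(benzyloxy)phenyl][(2S,3S)-3-[4-(benzyloxy)-2-bromophenyl]oxiran-2-yl]methanol
Product: 8 triisopropylsilyl ether of 7, [(S)-[3,4-bis(benzyloxy)phenyl][(2R,3S)-3-[4-(benzyloxy)-2-bromophenyl]oxiran-2-yl]methoxy]tri(propan-2-yl)silane
Conditions: TIPSOTf, 2,6-lutidine, CH2Cl2, −78 °C
Reagents that add atoms: triisopropylsilyl trifluoromethanesulfonate, CC(C)[Si](OS(=O)(=O)C(F)(F)F)(C(C)C)C(C)C
Why: O-silylation under buffered low-temperature conditions that spare the acid-sensitive aryl oxirane. The bulky silyl group is chosen because it does not migrate to a neighbouring alkoxide in steps 10 and 11 and falls to fluoride beside benzyl ethers.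

Step 7
Reactants: 9 2-chloro-4-hydroxybenzaldehyde
Product: 10 2-chloro-4-hydroxy-5-iodobenzaldehyde
Conditions: NIS, TFA (cat.), MeCN, 0 °C to rt
Reagents that add atoms: N-iodosuccinimide, O=C1CCC(=O)N1I
Why: Electrophilic aromatic iodination ortho to the hydroxyl group; C5 is favoured because the other ortho position lies between chlorine and oxygen.

Step 8
Reactants: 10 2-chloro-4-hydroxy-5-iodobenzaldehyde
Product: 11 4-(benzyloxy)-2-chloro-5-iodobenzaldehyde
Conditions: BnBr, K2CO3, DMF, rt
Reagents that add atoms: benzyl bromide, BrCc1ccccc1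
Why: Williamson etherification of the phenoxide.

Step 9
Reactants: 11 4-(benzyloxy)-2-chloro-5-iodobenzaldehyde
Product: 12 2-[4-(benzyloxy)-2-chloro-5-iodophenyl]-1,3-dioxolane
Conditions: HOCH2CH2OH, TsOH (cat.), toluene, reflux (water removal)
Reagents that add atoms: ethane-1,2-diol, OCCO
Why: Acid-catalysed acetalisation driven by removal of water; the dioxolane masks the aldehyde against the organomagnesium, hydride and base steps that follow.

Step 10
Reactants: 12 2-[4-(benzyloxy)-2-chloro-5-iodophenyl]-1,3-dioxolane; 8 triisopropylsilyl ether of the anti epoxy alcohol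
Product: 14 (1S,2R,3R)-3-[4-(benzyloxy)-2-bromophenyl]-3-[2-(benzyloxy)-4-chloro-5-(1,3-dioxolan-2-yl)phenyl]-1-[3,4-bis(benzyloxy)phenyl]-1-[(triisopropylsilyl)oxy]propan-2-ol, via arylmagnesium chloride 13 (not isolated)
Conditions: iPrMgCl·LiCl, THF, −30 °C; CuI (10 mol%), then 8, −30 to 0 °C
Reagents that add atoms: none
Why: Iodine–magnesium exchange takes only the iodide. The copper-catalysed opening of the aryl oxirane is an SN2 substitution at the benzylic carbon with inversion, the other oxirane carbon being shielded by the silyloxybenzyl group. This sets C4 of unit T in the relation that becomes 3,4-cis.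

Step 11
Reactants: 14 the silyloxy alcohol from step 10
Product: 15 2-O-benzyl ether of 14, (1S,2R,3R) configuration unchanged
Conditions: NaH, BnBr, Bu4NI (cat.), THF/DMF, 0 °C to rt
Reagents that add atoms: benzyl bromide, BrCc1ccccc1
Why: Williamson etherification of the secondary alkoxide; the triisopropylsilyl group is too bulky to migrate to the neighbouring alkoxide at this temperature, so the benzyl group ends up on the future O3.

Step 12
Reactants: 15 the benzyl silyl ether from step 11
Product: 16 (1S,2R,3R)-2-(benzyloxy)-3-[4-(benzyloxy)-2-bromophenyl]-3-[2-(benzyloxy)-4-chloro-5-(1,3-dioxolan-2-yl)phenyl]-1-[3,4-bis(benzyloxy)phenyl]propan-1-ol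
Conditions: TBAF, THF, rt
Reagents that add atoms: none
Why: Fluoride-induced desilylation frees only the benzylic hydroxyl that becomes O1; benzyl ethers, the acetal and both aryl halides are inert to fluoride.

Step 13
Reactants: 16 the bromo alcohol from step 12
Product: 17 (2S,3R)-3,7-bis(benzyloxy)-2-[3,4-bis(benzyloxy)phenyl]-4-[2-(benzyloxy)-4-chloro-5-(1,3-dioxolan-2-yl)phenyl]chromane, 2,3-trans-3,4-cis (protected unit T with the 4α-aryl group)
Conditions: CuI (20 mol%), 3,4,7,8-tetramethyl-1,10-phenanthroline, Cs2CO3, toluene, 110 °C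
Reagents that add atoms: none
Why: Ullmann-type copper-catalysed O-arylation of a secondary alcohol, run intramolecularly. Cs2CO3 turns the C2 hydroxyl into a monovalent copper alkoxide carried by the phenanthroline ligand; this complex activates the C8a–Br bond within its reach, and reductive elimination from trivalent copper forms C8a–O1. Ring C closes in a 6-exo sense, the alkoxide attacking the ipso carbon of a bromide held three atoms away; the five-membered alternative is excluded because O3 is a benzyl ether. No stereocentre is created: the carbinol C–O bond is never broken, so C2 keeps its configuration, and C3 and C4 carry no hydrogen that carbonate could remove. The step needs C–O coupling to outrun β-hydride elimination from the benzylic alkoxide, which the electron-rich tetramethylphenanthroline ligand favours. It also needs chemoselectivity between the two aryl halides: the chloride on ring A of unit M does not react with copper under these conditions and cannot be reached by the alkoxide.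

Step 14
Reactants: 17 protected unit T with the dioxolane
Product: 18 4-(benzyloxy)-2-chloro-5-[(2S,3R)-3,7-bis(benzyloxy)-2-[3,4-bis(benzyloxy)phenyl]-2,3-trans-3,4-cis-chroman-4-yl]benzaldehyde
Conditions: PPTS, acetone/H2O, 50 °C
Reagents that add atoms: water, O
Why: Mild acid-catalysed acetal hydrolysis; the weak acid is chosen so that the benzylic C2–O1 bond of the flavan does not ionise.

Step 15
Reactants: 18 the aldehyde from step 14; 4 1-[3,4-bis(benzyloxy)phenyl]ethan-1-one
Product: 19 (E)-1-[3,4-bis(benzyloxy)phenyl]-3-aryl-prop-2-en-1-one, aryl being the 4-(benzyloxy)-2-chloro-5-(unit T-4-yl)phenyl group of 18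
Conditions: KOH, EtOH/THF, rt
Reagents that add atoms: none
Why: Claisen–Schmidt condensation as in step 3; unit T holds only ethers and is stable to hydroxide at room temperature.

Step 16
Reactants: 19 the enone from step 15
Product: 20 (2R,3S)-trans-epoxy ketone of 19 (oxirane C3 on the chloroaryl ring, C2 on the carbonyl)
Conditions: poly-L-leucine, urea–H2O2, DBU, THF, rt
Reagents that add atoms: hydrogen peroxide (as its urea adduct), OO
Why: Juliá–Colonna epoxidation under catalyst control, with the same sense as in step 4; the stereocentres of unit T are five or more bonds from the enone and should not interfere.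

Step 17
Reactants: 20 the epoxy ketone from step 16
Product: 21 anti epoxy alcohol, (S)-carbinol next to the (2S,3S)-oxirane
Conditions: Zn(BH4)2, Et2O/THF, −20 °C; aq. NH4Cl
Reagents that add atoms: none
Why: Chelation-controlled reduction as in step 5 gives the anti isomer, which fixes the later C2 of unit M.

Step 18
Reactants: 21 the anti epoxy alcohol from step 17
Product: 22 triisopropylsilyl ether of 21 (oxirane carrying units T and M)
Conditions: TIPSOTf, 2,6-lutidine, CH2Cl2, −78 °C
Reagents that add atoms: triisopropylsilyl trifluoromethanesulfonate, CC(C)[Si](OS(=O)(=O)C(F)(F)F)(C(C)C)C(C)C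
Why: O-silylation as in step 6.

Step 19
Reactants: 23 (+)-catechin
Product: 24 5,7,3',4'-tetra-O-benzylcatechin
Conditions: BnBr, K2CO3, DMF, 0 °C to rt
Reagents that add atoms: benzyl bromide, BrCc1ccccc1
Why: Williamson etherification of the four phenols; carbonate does not deprotonate the aliphatic 3-hydroxyl.

Step 20
Reactants: 24 5,7,3',4'-tetra-O-benzylcatechin
Product: 25 3,5,7,3',4'-penta-O-benzylcatechin
Conditions: NaH, BnBr, DMF, 0 °C to rt
Reagents that add atoms: benzyl bromide, BrCc1ccccc1
Why: Williamson etherification of the secondary alkoxide.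

Step 21
Reactants: 25 penta-O-benzylcatechin
Product: 26 8-bromo-penta-O-benzylcatechin
Conditions: NBS, CH2Cl2, −78 °C to rt
Reagents that add atoms: N-bromosuccinimide, O=C1CCC(=O)N1Br
Why: Electrophilic aromatic bromination of the phloroglucinol ring; C8 is the more accessible of its two free positions and reacts first.

Step 22
Reactants: 26 8-bromo-penta-O-benzylcatechin
Product: 27 8-bromo-6-iodo-penta-O-benzylcatechin
Conditions: NIS, TFA (cat.), CH2Cl2, 0 °C to rt
Reagents that add atoms: N-iodosuccinimide, O=C1CCC(=O)N1I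
Why: Electrophilic aromatic iodination at C6, the only free position left on the most electron-rich ring.

Step 23
Reactants: 27 8-bromo-6-iodo-penta-O-benzylcatechin; 8 triisopropylsilyl ether of the anti epoxy alcohol
Product: 29 (1S,2R,3R)-3-[4-(benzyloxy)-2-bromophenyl]-1-[3,4-bis(benzyloxy)phenyl]-3-(8-bromo-penta-O-benzylcatechin-6-yl)-1-[(triisopropylsilyl)oxy]propan-2-ol, via arylmagnesium chloride 28 (not isolated)
Conditions: iPrMgCl·LiCl, THF, −20 °C; CuI (10 mol%), then 8, −20 to 0 °C
Reagents that add atoms: none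
Why: Iodine–magnesium exchange is much faster than bromine–magnesium exchange, so only C6 is metalated. The copper-catalysed SN2 opening of the oxirane at the benzylic carbon then sets C4 of unit B with inversion, as in step 10.

Step 24
Reactants: 29 the silyloxy alcohol from step 23
Product: 30 2-O-benzyl ether of 29
Conditions: NaH, BnBr, Bu4NI (cat.), THF/DMF, 0 °C to rt
Reagents that add atoms: benzyl bromide, BrCc1ccccc1
Why: Williamson etherification as in step 11.

Step 25
Reactants: 30 the benzyl silyl ether from step 24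
Product: 31 (1S,2R,3R)-2-(benzyloxy)-3-[4-(benzyloxy)-2-bromophenyl]-1-[3,4-bis(benzyloxy)phenyl]-3-(8-bromo-penta-O-benzylcatechin-6-yl)propan-1-ol
Conditions: TBAF, THF, rt
Reagents that add atoms: none
Why: Fluoride-induced desilylation as in step 12.

Step 26
Reactants: 31 the bromo alcohol from step 25
Product: 32 per-O-benzyl ent-fisetinidol-(4α→6)-catechin carrying bromine at C8 of the catechin unit (unit B 2S,3R, 2,3-trans-3,4-cis)
Conditions: CuI (20 mol%), 3,4,7,8-tetramethyl-1,10-phenanthroline, Cs2CO3, toluene, 110 °C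
Reagents that add atoms: none
Why: The same Ullmann-type intramolecular O-arylation as in step 13, with retention at C2. The C8 bromide of the catechin ring is flanked by two oxygen substituents, is electron-rich and is out of reach of the alkoxide, so only the bromide of ring A of unit B should couple.

Step 27
Reactants: 32 the 8-bromo dimer from step 26; 22 the oxirane carrying units T and M
Product: 35 open-chain unit M, (1S,2R,3R)-1-[3,4-bis(benzyloxy)phenyl]-1-[(triisopropylsilyl)oxy]propan-2-ol with C3 bearing C8 of the catechin unit of 32 and the chloroaryl ring of 22, via aryllithium 33 (not isolated), via arylmagnesium bromide 34 (not isolated)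
Conditions: t-BuLi (2 equiv), THF, −78 °C; MgBr2·OEt2; CuI (20 mol%), then 22, −30 to 0 °C
Reagents that add atoms: none
Why: Bromine–lithium exchange at C8 and transmetalation to magnesium give an aryl nucleophile that opens the oxirane of 22 at the benzylic carbon under copper catalysis with inversion (SN2). This forms the C4(M)–C8 bond in the 3,4-cis sense; the aryl chloride of 22 is inert to the organometallic at this temperature.

Step 28
Reactants: 35 the silyloxy alcohol from step 27
Product: 36 2-O-benzyl ether of 35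
Conditions: NaH, BnBr, Bu4NI (cat.), THF/DMF, 0 °C to rt
Reagents that add atoms: benzyl bromide, BrCc1ccccc1
Why: Williamson etherification as in step 11.

Step 29
Reactants: 36 the benzyl silyl ether from step 28
Product: 37 chloro alcohol, 36 with the free C1 hydroxyl (future O1 of unit M)
Conditions: TBAF, THF, rt
Reagents that add atoms: none
Why: Fluoride-induced desilylation as in step 12.

Step 30
Reactants: 37 the chloro alcohol from step 29
Product: 38 heptadeca-O-benzyl ether of the target (all four units closed)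
Conditions: [Pd(allyl)Cl]2 (5 mol%), RockPhos, Cs2CO3, toluene, 90 °C
Reagents that add atoms: none
Why: Buchwald–Hartwig etherification run intramolecularly: zerovalent palladium inserts into the only aryl halide left, the alkoxide displaces chloride on divalent palladium, and the bulky biaryl phosphine drives C–O reductive elimination ahead of β-hydride elimination. Ring C of unit M closes with retention at C2 because the carbinol C–O bond is not broken.

Step 31
Reactants: 38 the heptadeca-O-benzyl ether
Product: 39 target tetraflavanoid CNP0126838.1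
Conditions: H2 (1 atm), Pd(OH)2/C, THF/MeOH/H2O, rt
Reagents that add atoms: none
Why: Hydrogenolysis of the seventeen benzyl ethers under neutral conditions; the cyclic benzylic C2–O1 bonds and the diarylmethine C4 centres of flavans are not cleaved under these mild conditions.

## Compound list

1 | 2-bromo-4-hydroxybenzaldehyde | O=Cc1ccc(O)cc1Br | starting material
2 | 4-(benzyloxy)-2-bromobenzaldehyde | O=Cc1ccc(OCc9ccccc9)cc1Br | intermediate
3 | 1-(3,4-dihydroxyphenyl)ethan-1-one | CC(=O)c1ccc(O)c(O)c1 | starting material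
4 | 1-[3,4-bis(benzyloxy)phenyl]ethan-1-one | CC(=O)c1ccc(OCc9ccccc9)c(OCc9ccccc9)c1 | intermediate
5 | (E)-3-[4-(benzyloxy)-2-bromophenyl]-1-[3,4-bis(benzyloxy)phenyl]prop-2-en-1-one | O=C(/C=C/c1ccc(OCc9ccccc9)cc1Br)c1ccc(OCc9ccccc9)c(OCc9ccccc9)c1 | intermediate
6 | [(2R,3S)-3-[4-(benzyloxy)-2-bromophenyl]oxiran-2-yl][3,4-bis(benzyloxy)phenyl]methanone | O=C(c1ccc(OCc9ccccc9)c(OCc9ccccc9)c1)[C@@H]1O[C@H]1c1ccc(OCc9ccccc9)cc1Br | intermediate
7 | (S)-[3,4-bis(benzyloxy)phenyl][(2S,3S)-3-[4-(benzyloxy)-2-bromophenyl]oxiran-2-yl]methanol (anti) | O[C@@H](c1ccc(OCc9ccccc9)c(OCc9ccccc9)c1)[C@@H]1O[C@H]1c1ccc(OCc9ccccc9)cc1Br | intermediate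
8 | triisopropylsilyl ether of 7 | CC(C)[Si](C(C)C)(C(C)C)O[C@@H](c1ccc(OCc9ccccc9)c(OCc9ccccc9)c1)[C@@H]1O[C@H]1c1ccc(OCc9ccccc9)cc1Br | intermediate
9 | 2-chloro-4-hydroxybenzaldehyde | O=Cc1ccc(O)cc1Cl | starting material
10 | 2-chloro-4-hydroxy-5-iodobenzaldehyde | O=Cc1cc(I)c(O)cc1Cl | intermediate
11 | 4-(benzyloxy)-2-chloro-5-iodobenzaldehyde | O=Cc1cc(I)c(OCc9ccccc9)cc1Cl | intermediate
12 | 2-[4-(benzyloxy)-2-chloro-5-iodophenyl]-1,3-dioxolane | Ic1cc(C2OCCO2)c(Cl)cc1OCc9ccccc9 | intermediate
13 | [2-(benzyloxy)-4-chloro-5-(1,3-dioxolan-2-yl)phenyl]magnesium chloride | Cl[Mg]c1cc(C2OCCO2)c(Cl)cc1OCc9ccccc9 | intermediate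
14 | (1S,2R,3R)-3-[4-(benzyloxy)-2-bromophenyl]-3-[2-(benzyloxy)-4-chloro-5-(1,3-dioxolan-2-yl)phenyl]-1-[3,4-bis(benzyloxy)phenyl]-1-[(triisopropylsilyl)oxy]propan-2-ol | CC(C)[Si](C(C)C)(C(C)C)O[C@@H](c1ccc(OCc9ccccc9)c(OCc9ccccc9)c1)[C@H](O)[C@@H](c1ccc(OCc9ccccc9)cc1Br)c1cc(C2OCCO2)c(Cl)cc1OCc9ccccc9 | intermediate
15 | 2-O-benzyl ether of 14 | CC(C)[Si](C(C)C)(C(C)C)O[C@@H](c1ccc(OCc9ccccc9)c(OCc9ccccc9)c1)[C@H](OCc9ccccc9)[C@@H](c1ccc(OCc9ccccc9)cc1Br)c1cc(C2OCCO2)c(Cl)cc1OCc9ccccc9 | intermediate
16 | (1S,2R,3R)-2-(benzyloxy)-3-[4-(benzyloxy)-2-bromophenyl]-3-[2-(benzyloxy)-4-chloro-5-(1,3-dioxolan-2-yl)phenyl]-1-[3,4-bis(benzyloxy)phenyl]propan-1-ol | O[C@@H](c1ccc(OCc9ccccc9)c(OCc9ccccc9)c1)[C@H](OCc9ccccc9)[C@@H](c1ccc(OCc9ccccc9)cc1Br)c1cc(C2OCCO2)c(Cl)cc1OCc9ccccc9 | intermediate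
17 | (2S,3R)-3,7-bis(benzyloxy)-2-[3,4-bis(benzyloxy)phenyl]-4-[2-(benzyloxy)-4-chloro-5-(1,3-dioxolan-2-yl)phenyl]chromane, 2,3-trans-3,4-cis | C(c9ccccc9)Oc1ccc2c(c1)O[C@@H](c1ccc(OCc9ccccc9)c(OCc9ccccc9)c1)[C@H](OCc9ccccc9)[C@@H]2c1cc(C3OCCO3)c(Cl)cc1OCc9ccccc9 | intermediate
18 | 4-(benzyloxy)-2-chloro-5-[(2S,3R)-3,7-bis(benzyloxy)-2-[3,4-bis(benzyloxy)phenyl]-2,3-trans-3,4-cis-chroman-4-yl]benzaldehyde | C(c9ccccc9)Oc1ccc2c(c1)O[C@@H](c1ccc(OCc9ccccc9)c(OCc9ccccc9)c1)[C@H](OCc9ccccc9)[C@@H]2c1cc(C=O)c(Cl)cc1OCc9ccccc9 | intermediate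
19 | (E)-enone from 18 and 4 | C(c9ccccc9)Oc1ccc2c(c1)O[C@@H](c1ccc(OCc9ccccc9)c(OCc9ccccc9)c1)[C@H](OCc9ccccc9)[C@@H]2c1cc(/C=C/C(=O)c3ccc(OCc9ccccc9)c(OCc9ccccc9)c3)c(Cl)cc1OCc9ccccc9 | intermediate
20 | (2R,3S)-trans-epoxy ketone of 19 | C(c9ccccc9)Oc1ccc2c(c1)O[C@@H](c1ccc(OCc9ccccc9)c(OCc9ccccc9)c1)[C@H](OCc9ccccc9)[C@@H]2c1cc([C@@H]3O[C@H]3C(=O)c3ccc(OCc9ccccc9)c(OCc9ccccc9)c3)c(Cl)cc1OCc9ccccc9 | intermediate
21 | anti epoxy alcohol from 20, (S)-carbinol and (2S,3S)-oxirane | C(c9ccccc9)Oc1ccc2c(c1)O[C@@H](c1ccc(OCc9ccccc9)c(OCc9ccccc9)c1)[C@H](OCc9ccccc9)[C@@H]2c1cc([C@@H]3O[C@H]3[C@@H](O)c3ccc(OCc9ccccc9)c(OCc9ccccc9)c3)c(Cl)cc1OCc9ccccc9 | intermediate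
22 | triisopropylsilyl ether of 21 | C(c9ccccc9)Oc1ccc2c(c1)O[C@@H](c1ccc(OCc9ccccc9)c(OCc9ccccc9)c1)[C@H](OCc9ccccc9)[C@@H]2c1cc([C@@H]3O[C@H]3[C@@H](O[Si](C(C)C)(C(C)C)C(C)C)c3ccc(OCc9ccccc9)c(OCc9ccccc9)c3)c(Cl)cc1OCc9ccccc9 | intermediate
23 | (+)-catechin | O[C@H]1Cc2c(O)cc(O)cc2O[C@@H]1c1ccc(O)c(O)c1 | starting material
24 | 5,7,3',4'-tetra-O-benzylcatechin | O[C@H]1Cc2c(OCc9ccccc9)cc(OCc9ccccc9)cc2O[C@@H]1c1ccc(OCc9ccccc9)c(OCc9ccccc9)c1 | intermediate
25 | 3,5,7,3',4'-penta-O-benzylcatechin | C(c9ccccc9)O[C@H]1Cc2c(OCc9ccccc9)cc(OCc9ccccc9)cc2O[C@@H]1c1ccc(OCc9ccccc9)c(OCc9ccccc9)c1 | intermediate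
26 | 8-bromo-penta-O-benzylcatechin | C(c9ccccc9)O[C@H]1Cc2c(OCc9ccccc9)cc(OCc9ccccc9)c(Br)c2O[C@@H]1c1ccc(OCc9ccccc9)c(OCc9ccccc9)c1 | intermediate
27 | 8-bromo-6-iodo-penta-O-benzylcatechin | C(c9ccccc9)O[C@H]1Cc2c(OCc9ccccc9)c(I)c(OCc9ccccc9)c(Br)c2O[C@@H]1c1ccc(OCc9ccccc9)c(OCc9ccccc9)c1 | intermediate
28 | (8-bromo-penta-O-benzylcatechin-6-yl)magnesium chloride | C(c9ccccc9)O[C@H]1Cc2c(OCc9ccccc9)c([Mg]Cl)c(OCc9ccccc9)c(Br)c2O[C@@H]1c1ccc(OCc9ccccc9)c(OCc9ccccc9)c1 | intermediate
29 | (1S,2R,3R)-3-[4-(benzyloxy)-2-bromophenyl]-1-[3,4-bis(benzyloxy)phenyl]-3-(8-bromo-penta-O-benzylcatechin-6-yl)-1-[(triisopropylsilyl)oxy]propan-2-ol | CC(C)[Si](C(C)C)(C(C)C)O[C@@H](c1ccc(OCc9ccccc9)c(OCc9ccccc9)c1)[C@H](O)[C@@H](c1ccc(OCc9ccccc9)cc1Br)c1c(OCc9ccccc9)c2C[C@H](OCc9ccccc9)[C@@H](c3ccc(OCc9ccccc9)c(OCc9ccccc9)c3)Oc2c(Br)c1OCc9ccccc9 | intermediate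
30 | 2-O-benzyl ether of 29 | CC(C)[Si](C(C)C)(C(C)C)O[C@@H](c1ccc(OCc9ccccc9)c(OCc9ccccc9)c1)[C@H](OCc9ccccc9)[C@@H](c1ccc(OCc9ccccc9)cc1Br)c1c(OCc9ccccc9)c2C[C@H](OCc9ccccc9)[C@@H](c3ccc(OCc9ccccc9)c(OCc9ccccc9)c3)Oc2c(Br)c1OCc9ccccc9 | intermediate
31 | (1S,2R,3R)-2-(benzyloxy)-3-[4-(benzyloxy)-2-bromophenyl]-1-[3,4-bis(benzyloxy)phenyl]-3-(8-bromo-penta-O-benzylcatechin-6-yl)propan-1-ol | O[C@@H](c1ccc(OCc9ccccc9)c(OCc9ccccc9)c1)[C@H](OCc9ccccc9)[C@@H](c1ccc(OCc9ccccc9)cc1Br)c1c(OCc9ccccc9)c2C[C@H](OCc9ccccc9)[C@@H](c3ccc(OCc9ccccc9)c(OCc9ccccc9)c3)Oc2c(Br)c1OCc9ccccc9 | intermediate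
32 | per-O-benzyl ent-fisetinidol-(4α→6)-catechin, 8-bromide | C(c9ccccc9)Oc1ccc2c(c1)O[C@@H](c1ccc(OCc9ccccc9)c(OCc9ccccc9)c1)[C@H](OCc9ccccc9)[C@@H]2c1c(OCc9ccccc9)c2C[C@H](OCc9ccccc9)[C@@H](c3ccc(OCc9ccccc9)c(OCc9ccccc9)c3)Oc2c(Br)c1OCc9ccccc9 | intermediate
33 | 8-lithio derivative of 32 | C(c9ccccc9)Oc1ccc2c(c1)O[C@@H](c1ccc(OCc9ccccc9)c(OCc9ccccc9)c1)[C@H](OCc9ccccc9)[C@@H]2c1c(OCc9ccccc9)c2C[C@H](OCc9ccccc9)[C@@H](c3ccc(OCc9ccccc9)c(OCc9ccccc9)c3)Oc2c([Li])c1OCc9ccccc9 | intermediate
34 | 8-bromomagnesio derivative of 32 | C(c9ccccc9)Oc1ccc2c(c1)O[C@@H](c1ccc(OCc9ccccc9)c(OCc9ccccc9)c1)[C@H](OCc9ccccc9)[C@@H]2c1c(OCc9ccccc9)c2C[C@H](OCc9ccccc9)[C@@H](c3ccc(OCc9ccccc9)c(OCc9ccccc9)c3)Oc2c([Mg]Br)c1OCc9ccccc9 | intermediate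
35 | open-chain unit M, (1S,2R,3R), 1-O-triisopropylsilyl, free 2-hydroxyl | C(c9ccccc9)Oc1ccc2c(c1)O[C@@H](c1ccc(OCc9ccccc9)c(OCc9ccccc9)c1)[C@H](OCc9ccccc9)[C@@H]2c1cc([C@@H](c3c(OCc9ccccc9)c([C@@H]5c6ccc(OCc9ccccc9)cc6O[C@@H](c6ccc(OCc9ccccc9)c(OCc9ccccc9)c6)[C@@H]5OCc9ccccc9)c(OCc9ccccc9)c4C[C@H](OCc9ccccc9)[C@@H](c5ccc(OCc9ccccc9)c(OCc9ccccc9)c5)Oc34)[C@@H](O)[C@@H](O[Si](C(C)C)(C(C)C)C(C)C)c3ccc(OCc9ccccc9)c(OCc9ccccc9)c3)c(Cl)cc1OCc9ccccc9 | intermediate
36 | 2-O-benzyl ether of 35 | C(c9ccccc9)Oc1ccc2c(c1)O[C@@H](c1ccc(OCc9ccccc9)c(OCc9ccccc9)c1)[C@H](OCc9ccccc9)[C@@H]2c1cc([C@@H](c3c(OCc9ccccc9)c([C@@H]5c6ccc(OCc9ccccc9)cc6O[C@@H](c6ccc(OCc9ccccc9)c(OCc9ccccc9)c6)[C@@H]5OCc9ccccc9)c(OCc9ccccc9)c4C[C@H](OCc9ccccc9)[C@@H](c5ccc(OCc9ccccc9)c(OCc9ccccc9)c5)Oc34)[C@@H](OCc9ccccc9)[C@@H](O[Si](C(C)C)(C(C)C)C(C)C)c3ccc(OCc9ccccc9)c(OCc9ccccc9)c3)c(Cl)cc1OCc9ccccc9 | intermediate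
37 | chloro alcohol, 36 with free 1-hydroxyl | C(c9ccccc9)Oc1ccc2c(c1)O[C@@H](c1ccc(OCc9ccccc9)c(OCc9ccccc9)c1)[C@H](OCc9ccccc9)[C@@H]2c1cc([C@@H](c3c(OCc9ccccc9)c([C@@H]5c6ccc(OCc9ccccc9)cc6O[C@@H](c6ccc(OCc9ccccc9)c(OCc9ccccc9)c6)[C@@H]5OCc9ccccc9)c(OCc9ccccc9)c4C[C@H](OCc9ccccc9)[C@@H](c5ccc(OCc9ccccc9)c(OCc9ccccc9)c5)Oc34)[C@@H](OCc9ccccc9)[C@@H](O)c3ccc(OCc9ccccc9)c(OCc9ccccc9)c3)c(Cl)cc1OCc9ccccc9 | intermediate
38 | heptadeca-O-benzyl ether of the target | C(c9ccccc9)Oc1ccc2c(c1)O[C@@H](c1ccc(OCc9ccccc9)c(OCc9ccccc9)c1)[C@H](OCc9ccccc9)[C@@H]2c1cc2c(cc1OCc9ccccc9)O[C@@H](c1ccc(OCc9ccccc9)c(OCc9ccccc9)c1)[C@H](OCc9ccccc9)[C@@H]2c1c(OCc9ccccc9)c([C@@H]2c3ccc(OCc9ccccc9)cc3O[C@@H](c3ccc(OCc9ccccc9)c(OCc9ccccc9)c3)[C@@H]2OCc9ccccc9)c(OCc9ccccc9)c2c1O[C@H](c1ccc(OCc9ccccc9)c(OCc9ccccc9)c1)[C@@H](OCc9ccccc9)C2 | intermediate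
39 | CNP0126838.1, ent-fisetinidol-(4α→6)-ent-fisetinidol-(4α→8)-catechin-(6→4α)-ent-fisetinidol | Oc1ccc2c(c1)O[C@@H](c1ccc(O)c(O)c1)[C@H](O)[C@@H]2c1cc2c(cc1O)O[C@@H](c1ccc(O)c(O)c1)[C@H](O)[C@@H]2c1c(O)c([C@@H]2c3ccc(O)cc3O[C@@H](c3ccc(O)c(O)c3)[C@@H]2O)c(O)c2c1O[C@H](c1ccc(O)c(O)c1)[C@@H](O)C2 | target

## Step count and least certain steps

Total: 31 steps. Longest linear sequence: 19 steps (steps 1, 3 to 6, 10 to 18, 27 to 31).

**Step 13 (key step).** The most likely failure is β-hydride elimination from the copper alkoxide of the benzylic alcohol, which would oxidise the alcohol and reduce the bromide. The second is a stalled reaction, because the bromide sits next to the bulky diarylmethyl carbon. The fallback gives up the alkoxide-to-arene coupling and forms O1–C2 from a phenol instead. It sets out from 15: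
- Miyaura borylation (PdCl2(dppf), bis(pinacolato)diboron, KOAc, dioxane, 80 °C) should take the bromide and spare the chloride, giving the pinacol boronate F1.
- Oxidation with NaBO3 in THF/water should give the phenol F2, and TBAF the phenol alcohol F3.
- Catalytic trifluoroacetic acid in wet CH2Cl2 should ionise the dialkoxybenzylic alcohol, and the phenol should close ring C trans to the O3 benzyl ether. The dioxolane is hydrolysed in the same medium, so the route is rejoined at aldehyde 18.
- The C2 configuration would then rest on the preference for the 2,3-trans ring and no longer on retention.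

**Step 27.** The di-ortho-substituted arylcopper species may be too hindered for the benzylic oxirane carbon, and the magnesium halide may promote rearrangement or ionisation of the oxirane, with loss of stereospecificity. Both partners are valuable. Steps 10 and 23 are the same reaction with cheaper partners and will show beforehand how far it carries. The fallback is a Friedel–Crafts-type opening. It sets out from 32:
- Bromine–lithium exchange with n-BuLi and quenching with methanol should give the debrominated dimer F4, whose only free position on the phloroglucinol ring is C8.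
- F4 and oxirane 22 are combined with BF3·OEt2 in CH2Cl2 at −78 °C, where the arene should open the activated oxirane at the benzylic carbon from the face opposite the leaving oxygen. This rejoins the route at 35.

**Step 30.** β-Hydride elimination from the palladium alkoxide would give the aryl ketone and the dechlorinated arene, and oxidative addition into the hindered, electron-rich chloride may be slow. The fallback again moves the bond formation to O1–C2. It sets out from 36:
- Palladium-catalysed hydroxylation of the aryl chloride (Pd2(dba)3, 2-di-tert-butylphosphino-2',4',6'-triisopropylbiphenyl, KOH, dioxane/water, 100 °C) should give the phenol silyl ether F5.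
- TBAF should give the phenol alcohol F6.
- Catalytic trifluoroacetic acid in CH2Cl2 should close ring C of unit M through the benzylic cation, trans to O3, and rejoin the route at 38.

**Step 16.** Hydroperoxide addition inside the peptide may be slow or poorly face-selective for an enone that is electron-rich, ortho-substituted and attached to the bulky unit T. The fallback replaces nucleophilic by directed electrophilic epoxidation. It sets out from 19:
- Luche reduction (NaBH4, CeCl3·7H2O, MeOH/THF) should give the allylic alcohol F7 as both carbinol epimers.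
- Sharpless epoxidation under kinetic-resolution conditions (Ti(OiPr)4, L-(+)-diisopropyl tartrate, t-BuOOH, molecular sieves, CH2Cl2, −20 °C) should epoxidise only the epimer that leads to the anti epoxy alcohol, which rejoins the route at 21.
- The unreacted epimer can be oxidised back to 19 with MnO2.

## Further compounds

F1 | step 13 | pinacol boronate from 15 (boron in place of bromine) | CC(C)[Si](C(C)C)(C(C)C)O[C@@H](c1ccc(OCc9ccccc9)c(OCc9ccccc9)c1)[C@H](OCc9ccccc9)[C@@H](c1ccc(OCc9ccccc9)cc1B2OC(C)(C)C(C)(C)O2)c1cc(C2OCCO2)c(Cl)cc1OCc9ccccc9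
F2 | step 13 | phenol from F1 | CC(C)[Si](C(C)C)(C(C)C)O[C@@H](c1ccc(OCc9ccccc9)c(OCc9ccccc9)c1)[C@H](OCc9ccccc9)[C@@H](c1ccc(OCc9ccccc9)cc1O)c1cc(C2OCCO2)c(Cl)cc1OCc9ccccc9
F3 | step 13 | phenol alcohol from F2 | O[C@@H](c1ccc(OCc9ccccc9)c(OCc9ccccc9)c1)[C@H](OCc9ccccc9)[C@@H](c1ccc(OCc9ccccc9)cc1O)c1cc(C2OCCO2)c(Cl)cc1OCc9ccccc9
F4 | step 27 | debrominated dimer, per-O-benzyl ent-fisetinidol-(4α→6)-catechin | C(c9ccccc9)Oc1ccc2c(c1)O[C@@H](c1ccc(OCc9ccccc9)c(OCc9ccccc9)c1)[C@H](OCc9ccccc9)[C@@H]2c1c(OCc9ccccc9)c2C[C@H](OCc9ccccc9)[C@@H](c3ccc(OCc9ccccc9)c(OCc9ccccc9)c3)Oc2cc1OCc9ccccc9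
F5 | step 30 | phenol silyl ether from 36 (hydroxyl in place of chlorine) | C(c9ccccc9)Oc1ccc2c(c1)O[C@@H](c1ccc(OCc9ccccc9)c(OCc9ccccc9)c1)[C@H](OCc9ccccc9)[C@@H]2c1cc([C@@H](c3c(OCc9ccccc9)c([C@@H]5c6ccc(OCc9ccccc9)cc6O[C@@H](c6ccc(OCc9ccccc9)c(OCc9ccccc9)c6)[C@@H]5OCc9ccccc9)c(OCc9ccccc9)c4C[C@H](OCc9ccccc9)[C@@H](c5ccc(OCc9ccccc9)c(OCc9ccccc9)c5)Oc34)[C@@H](OCc9ccccc9)[C@@H](O[Si](C(C)C)(C(C)C)C(C)C)c3ccc(OCc9ccccc9)c(OCc9ccccc9)c3)c(O)cc1OCc9ccccc9
F6 | step 30 | phenol alcohol from F5 | C(c9ccccc9)Oc1ccc2c(c1)O[C@@H](c1ccc(OCc9ccccc9)c(OCc9ccccc9)c1)[C@H](OCc9ccccc9)[C@@H]2c1cc([C@@H](c3c(OCc9ccccc9)c([C@@H]5c6ccc(OCc9ccccc9)cc6O[C@@H](c6ccc(OCc9ccccc9)c(OCc9ccccc9)c6)[C@@H]5OCc9ccccc9)c(OCc9ccccc9)c4C[C@H](OCc9ccccc9)[C@@H](c5ccc(OCc9ccccc9)c(OCc9ccccc9)c5)Oc34)[C@@H](OCc9ccccc9)[C@@H](O)c3ccc(OCc9ccccc9)c(OCc9ccccc9)c3)c(O)cc1OCc9ccccc9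
F7 | step 16 | allylic alcohol from 19 (both carbinol epimers) | C(c9ccccc9)Oc1ccc2c(c1)O[C@@H](c1ccc(OCc9ccccc9)c(OCc9ccccc9)c1)[C@H](OCc9ccccc9)[C@@H]2c1cc(/C=C/C(O)c3ccc(OCc9ccccc9)c(OCc9ccccc9)c3)c(Cl)cc1OCc9ccccc9
A1 | alternative 1 | per-O-benzyl tetramer with 3-O-acetyl ent-fisetinidol units | C(c9ccccc9)Oc1ccc2c(c1)O[C@@H](c1ccc(OCc9ccccc9)c(OCc9ccccc9)c1)[C@H](OC(C)=O)[C@@H]2c1cc2c(cc1OCc9ccccc9)O[C@@H](c1ccc(OCc9ccccc9)c(OCc9ccccc9)c1)[C@H](OC(C)=O)[C@@H]2c1c(OCc9ccccc9)c([C@@H]2c3ccc(OCc9ccccc9)cc3O[C@@H](c3ccc(OCc9ccccc9)c(OCc9ccccc9)c3)[C@@H]2OC(C)=O)c(OCc9ccccc9)c2c1O[C@H](c1ccc(OCc9ccccc9)c(OCc9ccccc9)c1)[C@@H](OCc1ccccc1)C2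
A2 | alternative 2 | 6,8-bis(3-benzyloxy-3,4-cis-dihydrocoumarin-4-yl) penta-O-benzylcatechin, brominated on one lactone ring | Brc1cc2c(cc1OCc9ccccc9)OC(=O)[C@H](OCc9ccccc9)[C@@H]2c1c(OCc9ccccc9)c([C@@H]2c3ccc(OCc9ccccc9)cc3OC(=O)[C@@H]2OCc9ccccc9)c(OCc9ccccc9)c2c1O[C@H](c1ccc(OCc9ccccc9)c(OCc9ccccc9)c1)[C@@H](OCc1ccccc1)C2
A3 | alternative 3 | 2,4-trans-4-arylflavan-3-one (racemic, needed enantiomer drawn) | C(c1ccccc1)Oc1ccc2c(c1)O[C@@H](c1ccc(OCc3ccccc3)c(OCc3ccccc3)c1)C(=O)[C@@H]2c1cc(Br)c(OCOC)cc1OCc1ccccc1
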